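Begin at early times, with the first readings of these runs, and reckon what alder and cedar hold at their ends.

common to all: precatalyst 0.5 mol%

| flask | left-handed substrate | right-handed substrate | partner | remark | time |
|---|---|---|---|---|---|
| south-east | 0.025 M | 0.025 M | 3 equiv | run made earlier |  |
| south | 0.038 M | 0.038 M | 3 equiv | run made earlier |  |
| north | 0.050 M | 0.050 M | 6 equiv | run made earlier |  |
| alder | 0.050 M | 0.050 M | 3.00 equiv |  | 5.0 min |
| cedar | 0.050 M | 0.050 M | 3.00 equiv |  | 10 min |

| run | time / min | right-handed substrate / % | left-handed substrate / % | left-handed product / % |
|---|---|---|---|---|
| south-east | 0.833 | 49.7 | 50.1 | 0 |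
| south-east | 1.50 | 50.0 | 50.1 | 0 |
| south-east | 2.50 | 50.4 | 49.7 | 1.1 |
| south-east | 3.00 | 50.5 | 49.7 | 0.4 |
| south-east | 4.00 | 49.5 | 47.9 | 1.1 |
| south-east | 5.00 | 50.2 | 48.3 | 3.2 |
| south | 0.333 | 50.3 | 49.9 | 1.2 |
| south | 1.00 | 48.9 | 49.2 | 0.3 |
| south | 2.00 | 49.9 | 48.0 | 0.9 |
| south | 2.50 | 49.8 | 48.8 | 1.9 |
| south | 4.00 | 50.2 | 46.2 | 3.3 |
| south | 5.00 | 49.5 | 44.3 | 4.8 |
| north | 1.00 | 50.4 | 48.5 | 1.0 |
| north | 2.00 | 50.4 | 44.7 | 5.4 |
| north | 3.00 | 49.3 | 36.1 | 12.1 |
| north | 4.00 | 49.7 | 26.9 | 18.2 |
| north | 5.00 | 49.5 | 18.3 | 26.4 |

(readings scatter by 0.5 percentage points)

- free catalyst is single-handed; left-handed substrate and right-handed substrate are mirror images of each other, charged as a racemate, each of them at the stated concentration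
- what was read earlier has a scatter of 0.5 percentage points, one standard deviation
- reactions considered so far: partner + catalyst intermediate A -> free catalyst + left-handed product; free catalyst + right-handed substrate <-> catalyst intermediate B; partner -> decomposition product; free catalyst + left-handed substrate <-> catalyst intermediate A; partner + catalyst intermediate B -> free catalyst + right-handed product; left-handed product <-> right-handed product; partner + precatalyst -> free catalyst + spent reagent
- an excess is the difference of the two amounts in percent of their sum
- an excess is below zero if the other one leads

- which one finishes higher in excess of right-handed substrate over left-handed substrate among what is left of the two ("neither" within 2 percentage points) (alder / cedar / neither)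
- excess of right-handed substrate over left-handed substrate among what is left of the two at the end, alder
- excess of right-handed substrate over left-handed substrate among what is left of the two at the end, cedar

North looks contradictory: its left-handed substrate falls by 3.8 percentage points between 1.00 min and 2.00 min, but by 8.6 points between 4.00 min and 5.00 min, with less of it present. North's right-handed substrate stays near its start, so take the gap, right-handed minus left-handed substrate, as the loss. From 2.00 min to 4.00 min north's gap reads 4.00-fold larger, and the squared time ratio is 4.00.

Read this as catalyst still forming: partner makes it from precatalyst, then partner turns it over. Treat the partner spent as a correction, one partner per left-handed substrate lost. The correction disappears in the spend ratio, partner spent over partner left, which in this estimate grows in proportion to loading, equivalents, substrate concentration squared and time squared.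

Measure gap and partner against both substrates charged. On that scale north's partner is 3, and at 4.00 min its ratio reads 0.0823. Test it on south: the ratio scales to 0.0371, a gap of 5.4 points, against 5.2 points read.

On that scale alder and cedar carry partner 1.50. Alder's ratio is 0.0643, its gap 9.1 points, its excess 9.96 %. Cedar's ratio is 0.257, its gap 31 points, its excess 44.2 %.

The forecast, with “partner acting in both activation and turnover”, says cedar, 10.5 % for alder, higher than my figure, and 39 % for cedar, lower than my figure.

The flasks give 10.6 % for alder and 45.0 % for cedar, so cedar finishes higher.

    partner + catalyst intermediate A → free catalyst + left-handed product (k = 9.50 /M/s)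
    free catalyst + right-handed substrate ⇌ catalyst intermediate B (K = 7.80 /M, k = 950 /M/s)
    partner → decomposition product (k = 1.70 × 10⁻⁶ /s)
    free catalyst + left-handed substrate ⇌ catalyst intermediate A (K = 380 /M, k = 1700 /M/s)
    partner + catalyst intermediate B → free catalyst + right-handed product (k = 3.30 /M/s)
    left-handed product ⇌ right-handed product (k = 0.00260 /s)
    partner + precatalyst → free catalyst + spent reagent (k = 0.00500 /M/s)

In cedar at 6.53 min, the step from partner and catalyst intermediate A gives that intermediate a half-life of 0.54 s, far shorter than the 22 min it gives partner. At the end of cedar, 66.1 % of the catalyst charged is still precatalyst, and catalyst intermediate A, the resting state of the round, stands at 27.3 %, above free catalyst and catalyst intermediate B. The spend ratio leaves cedar 79.6 % of its partner, and 79 % stands there. Scaled by loading to cedar's neighbour with 0.12 mol% of precatalyst, the ratio becomes 0.0617, a gap of 8.7 points and an excess of 9.53 %; that flask gives 9.45 %.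

(The readings were computed for substances that don't exist; noise was put on by code.)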